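The pyranone (ring C) is cut at C3–C4 and O1–C2. C4 together with ring A and O1 is a salicyloyl unit, and C2=C3, with ring B on C2 and the C9H2–C10H chain on C3, is the two-carbon unit of an unsymmetrical aryl alkyl alkyne. A rhodium-catalysed oxidative annulation of 2-hydroxy-4,6-dimethoxybenzaldehyde with that alkyne forms both bonds and ring C in one operation. The alkyne already carries the 2'-bromide, the 4'-benzyl ether and the (R)-C10/C11 diol as an acetonide (from methyl (R)-glycerate acetonide). Oxepine closure by C–O coupling, phenol unmasking, C6 iodination and Suzuki alkenylation then complete the target.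

Key step: step 8

Remark: flavone locants are used (side chain C9H2 on C3, stereogenic C10H, carbinol C11). For 14–17, 20, 21 and F6 the name "oxepinoflavone" denotes the target's tetracyclic core, a flavone in which C3–C9H2–C10H–O–C2' close a seven-membered ring and C10 bears C(CH3)2OH.

Step 1
Reactants: 1 methyl (R)-2,2-dimethyl-1,3-dioxolane-4-carboxylate
Product: 2 2-[(4R)-2,2-dimethyl-1,3-dioxolan-4-yl]propan-2-ol
Conditions: MeMgBr (3 equiv), THF, 0 °C to rt; then H2O
Reagents that add atoms: methylmagnesium bromide, C[Mg]Br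
Why: Double Grignard addition to the ester should give the tertiary carbinol (the future C11) without breaking any bond of the stereocentre (the future C10), which is not enolised under these conditions.

Step 2
Reactants: 2 2-[(4R)-2,2-dimethyl-1,3-dioxolan-4-yl]propan-2-ol
Product: 3 (2R)-3-methylbutane-1,2,3-triol
Conditions: Dowex 50W (H+ form), H2O–MeOH, 50 °C
Reagents that add atoms: none
Why: Acid-catalysed acetal hydrolysis frees the terminal 1,2-diol, and no bond to the stereocentre is broken.

Step 3
Reactants: 3 (2R)-3-methylbutane-1,2,3-triol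
Product: 4 (2R)-2,3-dihydroxy-3-methylbutyl 4-methylbenzenesulfonate
Conditions: TsCl (1.05 equiv), Bu2SnO (2 mol %), Et3N, MeCN, 0 °C to rt
Reagents that add atoms: 4-toluenesulfonyl chloride, Cc1ccc(cc1)S(Cl)(=O)=O
Why: Tin-acetal-catalysed regioselective sulfonylation of a terminal 1,2-diol should place the tosylate on the primary hydroxyl only, the secondary and tertiary hydroxyls being far less reactive.

Step 4
Reactants: 4 (2R)-2,3-dihydroxy-3-methylbutyl 4-methylbenzenesulfonate
Product: 6 (3R)-2-methylhex-5-yne-2,3-diol, via terminal epoxide 5 (not isolated)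
Conditions: LiC≡CH·H2NCH2CH2NH2 (4 equiv), DMSO, 0 °C to rt; then H2O
Reagents that add atoms: lithium acetylide (ethylenediamine complex), [Li]C#C
Why: Intramolecular Williamson closure of the secondary alkoxide onto the primary tosylate (3-exo-tet) should give epoxy carbinol 5, which the acetylide opens by SN2 attack at its CH2 carbon, so the C–O bond of the stereocentre is never broken (a Payne equilibration, if it occurs, regenerates the same terminal epoxide).

Step 5
Reactants: 6 (3R)-2-methylhex-5-yne-2,3-diol
Product: 7 (4R)-2,2,5,5-tetramethyl-4-(prop-2-yn-1-yl)-1,3-dioxolane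
Conditions: Me2C(OMe)2, camphorsulfonic acid (cat.), CH2Cl2, rt
Reagents that add atoms: 2,2-dimethoxypropane, COC(C)(C)OC
Why: Acid-catalysed transketalisation protects the secondary/tertiary 1,2-diol as its acetonide, which shields both hydroxyls from the oxidative conditions of the key step.

Step 6
Reactants: 8 3-bromo-4-iodophenol
Product: 9 4-(benzyloxy)-2-bromo-1-iodobenzene
Conditions: BnBr, K2CO3, acetone, 55 °C
Reagents that add atoms: benzyl bromide, BrCc1ccccc1
Why: Williamson etherification of the phenoxide is straightforward and leaves both aryl halides untouched.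

Step 7
Reactants: 7 (4R)-2,2,5,5-tetramethyl-4-(prop-2-yn-1-yl)-1,3-dioxolane and 9 4-(benzyloxy)-2-bromo-1-iodobenzene
Product: 10 (4R)-4-{3-[4-(benzyloxy)-2-bromophenyl]prop-2-yn-1-yl}-2,2,5,5-tetramethyl-1,3-dioxolane
Conditions: PdCl2(PPh3)2 (2 mol %), CuI (4 mol %), Et3N, THF, rt
Reagents that add atoms: none
Why: Sonogashira coupling at room temperature should engage only the C–I bond, because zerovalent palladium adds to aryl iodides far faster than to aryl bromides, so the bromide is kept for the oxepine closure.

Step 8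
Reactants: 10 (4R)-4-{3-[4-(benzyloxy)-2-bromophenyl]prop-2-yn-1-yl}-2,2,5,5-tetramethyl-1,3-dioxolane and 11 2-hydroxy-4,6-dimethoxybenzaldehyde
Product: 12 2-[4-(benzyloxy)-2-bromophenyl]-5,7-dimethoxy-3-{[(4R)-2,2,5,5-tetramethyl-1,3-dioxolan-4-yl]methyl}-4H-chromen-4-one
Conditions: [Cp*RhCl2]2 (2.5 mol %), Cu(OAc)2 (2.2 equiv), NaOAc (1 equiv), o-xylene, 120 °C, N2
Reagents that add atoms: none
Why: Acetate-assisted binding of the phenoxide of 11 to trivalent rhodium and cleavage of the formyl C–H bond should give a five-membered acyl rhodacycle; the alkyne of 10 then inserts into the rhodium–acyl bond to a seven-membered oxa-rhodacycle, C–O reductive elimination releases the chromone, and Cu(OAc)2 returns monovalent rhodium to the trivalent state. The closest known reaction type is the rhodium-catalysed oxidative coupling of salicylaldehydes with internal alkynes to 2,3-disubstituted chromones. Ring C is closed in a formal [4+2] oxidative annulation whose last bond, O1–C2, is made by reductive elimination from the metallacycle and not by an exo or endo nucleophilic attack. No stereocentre is formed, and C10 lies outside all bonds made or broken, so its R configuration is carried through unchanged. The step needs regioselective insertion (the ring B carbon to rhodium and then to O1, the C9-bearing carbon to the acyl carbon), which the conjugating 4-benzyloxyaryl group and the smaller CH2 substituent on the other alkyne carbon should secure, as is usual for aryl alkyl alkynes. It also needs chemoselectivity for the formyl C–H bond over the aryl bromide, benzyl ether and acetonide, which should hold because neither trivalent rhodium nor divalent copper adds oxidatively to C–Br and the only acid present is buffered acetic acid.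

Step 9
Reactants: 12 2-[4-(benzyloxy)-2-bromophenyl]-5,7-dimethoxy-3-{[(4R)-2,2,5,5-tetramethyl-1,3-dioxolan-4-yl]methyl}-4H-chromen-4-one
Product: 13 2-[4-(benzyloxy)-2-bromophenyl]-3-[(2R)-2,3-dihydroxy-3-methylbutyl]-5,7-dimethoxy-4H-chromen-4-one
Conditions: 2 M aq. HCl, THF, 40 °C
Reagents that add atoms: none
Why: Acid-catalysed acetal hydrolysis releases the C10/C11 diol, while the chromone, the benzyl ether and the aryl bromide are inert to dilute acid.

Step 10
Reactants: 13 2-[4-(benzyloxy)-2-bromophenyl]-3-[(2R)-2,3-dihydroxy-3-methylbutyl]-5,7-dimethoxy-4H-chromen-4-one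
Product: 14 (10R)-4'-benzyloxy-5,7-dimethoxyoxepinoflavone
Conditions: Pd(OAc)2 (5 mol %), 2-(di-tert-butylphosphino)-1,1'-binaphthyl (6 mol %), Cs2CO3 (1.5 equiv), toluene, 80 °C
Reagents that add atoms: none
Why: Palladium-catalysed intramolecular C–O coupling (Buchwald-type etherification) should close the seven-membered oxepine through the secondary C10 alkoxide rather than an eight-membered ring through the tertiary one, the bulky phosphine favouring C–O reductive elimination over β-hydride elimination, and since the C10–O bond is not broken the R configuration is retained.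

Step 11
Reactants: 14 (10R)-4'-benzyloxy-5,7-dimethoxyoxepinoflavone
Product: 15 (10R)-5,4'-dihydroxy-7-methoxyoxepinoflavone
Conditions: BCl3 (5 equiv), C6HMe5 (3 equiv), CH2Cl2, −78 to −20 °C; then MeOH, H2O
Reagents that add atoms: none
Why: In this Lewis-acid ether cleavage BCl3 chelated between the C4 carbonyl and O5 removes only the peri 5-methyl group and, with pentamethylbenzene as cation trap, the benzyl group, whereas the 7-methyl ether, the cyclic C10–O–C2' ether and the inductively deactivated β-aryloxy tertiary carbinol should survive at low temperature.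

Step 12
Reactants: 15 (10R)-5,4'-dihydroxy-7-methoxyoxepinoflavone
Product: 16 (10R)-4'-acetoxy-5-hydroxy-7-methoxyoxepinoflavone
Conditions: Ac2O (1.1 equiv), pyridine, CH2Cl2, 0 °C
Reagents that add atoms: acetic anhydride, CC(=O)OC(C)=O
Why: Selective O-acetylation should occur at the free 4'-phenol, which reacts much faster than the 5-hydroxyl hydrogen-bonded to the C4 carbonyl and than the hindered tertiary alcohol.

Step 13
Reactants: 16 (10R)-4'-acetoxy-5-hydroxy-7-methoxyoxepinoflavone
Product: 17 (10R)-4'-acetoxy-5-hydroxy-6-iodo-7-methoxyoxepinoflavone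
Conditions: BnMe3N·ICl2 (1.05 equiv), CaCO3, CH2Cl2–MeOH, rt
Reagents that add atoms: benzyltrimethylammonium dichloroiodate, C[N+](C)(C)Cc1ccccc1.Cl[I-]Cl
Why: Electrophilic aromatic iodination of 5-hydroxy-7-alkoxyflavones with dichloroiodate under buffered conditions is known to go ortho to the free 5-hydroxyl at C6, and the acetate keeps ring B from reacting as a phenol.

Step 14
Reactants: 18 3-methylbut-1-yne
Product: 19 (E)-4,4,5,5-tetramethyl-2-(3-methylbut-1-en-1-yl)-1,3,2-dioxaborolane
Conditions: pinacolborane, Cp2ZrHCl (5 mol %), Et3N (10 mol %), neat, sealed tube, 60 °C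
Reagents that add atoms: pinacolborane, B1OC(C)(C)C(C)(C)O1
Why: Zirconocene-hydride-catalysed hydroboration of a terminal alkyne is a syn, anti-Markovnikov addition and should therefore deliver the (E)-alkenylboronate only.

Step 15
Reactants: 17 (10R)-4'-acetoxy-5-hydroxy-6-iodo-7-methoxyoxepinoflavone and 19 (E)-4,4,5,5-tetramethyl-2-(3-methylbut-1-en-1-yl)-1,3,2-dioxaborolane
Product: 21 (10R)-5,4'-dihydroxy-7-methoxy-6-[(E)-3-methylbut-1-en-1-yl]oxepinoflavone (target CNP0216454.1), via 6-iodo diphenol 20 (not isolated)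
Conditions: Pd(OAc)2 (5 mol %), SPhos (10 mol %), K3PO4 (aq, 4 equiv), dioxane, 80 °C; aq. NH4Cl work-up
Reagents that add atoms: none
Why: Aqueous phosphate should first hydrolyse the aryl acetate to diphenol 20, and Suzuki–Miyaura coupling of the hindered C6 iodide with the alkenylboronate then installs the side chain with retention of the E geometry, no acid being present that could cyclise the ortho-hydroxystyrene.

Compound list
1 | methyl (R)-2,2-dimethyl-1,3-dioxolane-4-carboxylate | COC(=O)[C@H]1COC(C)(C)O1 | starting material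
2 | 2-[(4R)-2,2-dimethyl-1,3-dioxolan-4-yl]propan-2-ol | CC(C)(O)[C@H]1COC(C)(C)O1 | intermediate
3 | (2R)-3-methylbutane-1,2,3-triol | CC(C)(O)[C@H](O)CO | intermediate
4 | (2R)-2,3-dihydroxy-3-methylbutyl 4-methylbenzenesulfonate | CC(C)(O)[C@H](O)COS(=O)(=O)c1ccc(C)cc1 | intermediate
5 | 2-[(2R)-oxiran-2-yl]propan-2-ol (terminal epoxide, not isolated) | CC(C)(O)[C@H]1CO1 | intermediate
6 | (3R)-2-methylhex-5-yne-2,3-diol | CC(C)(O)[C@H](O)CC#C | intermediate
7 | (4R)-2,2,5,5-tetramethyl-4-(prop-2-yn-1-yl)-1,3-dioxolane | C#CC[C@H]1OC(C)(C)OC1(C)C | intermediate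
8 | 3-bromo-4-iodophenol | Oc1ccc(I)c(Br)c1 | starting material
9 | 4-(benzyloxy)-2-bromo-1-iodobenzene | Ic1ccc(OCc2ccccc2)cc1Br | intermediate
10 | (4R)-4-{3-[4-(benzyloxy)-2-bromophenyl]prop-2-yn-1-yl}-2,2,5,5-tetramethyl-1,3-dioxolane | Brc1cc(OCc2ccccc2)ccc1C#CC[C@H]1OC(C)(C)OC1(C)C | intermediate
11 | 2-hydroxy-4,6-dimethoxybenzaldehyde | COc1cc(O)c(C=O)c(OC)c1 | starting material
12 | 2-[4-(benzyloxy)-2-bromophenyl]-5,7-dimethoxy-3-{[(4R)-2,2,5,5-tetramethyl-1,3-dioxolan-4-yl]methyl}-4H-chromen-4-one | COc1cc2oc(-c3ccc(OCc4ccccc4)cc3Br)c(C[C@H]3OC(C)(C)OC3(C)C)c(=O)c2c(OC)c1 | intermediate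
13 | 2-[4-(benzyloxy)-2-bromophenyl]-3-[(2R)-2,3-dihydroxy-3-methylbutyl]-5,7-dimethoxy-4H-chromen-4-one | COc1cc2oc(-c3ccc(OCc4ccccc4)cc3Br)c(C[C@@H](O)C(C)(C)O)c(=O)c2c(OC)c1 | intermediate
14 | (10R)-4'-benzyloxy-5,7-dimethoxyoxepinoflavone | COc1cc2oc3c(c(=O)c2c(OC)c1)C[C@H](C(C)(C)O)Oc1cc(OCc2ccccc2)ccc1-3 | intermediate
15 | (10R)-5,4'-dihydroxy-7-methoxyoxepinoflavone | COc1cc2oc3c(c(=O)c2c(O)c1)C[C@H](C(C)(C)O)Oc1cc(O)ccc1-3 | intermediate
16 | (10R)-4'-acetoxy-5-hydroxy-7-methoxyoxepinoflavone | COc1cc2oc3c(c(=O)c2c(O)c1)C[C@H](C(C)(C)O)Oc1cc(OC(C)=O)ccc1-3 | intermediate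
17 | (10R)-4'-acetoxy-5-hydroxy-6-iodo-7-methoxyoxepinoflavone | COc1cc2oc3c(c(=O)c2c(O)c1I)C[C@H](C(C)(C)O)Oc1cc(OC(C)=O)ccc1-3 | intermediate
18 | 3-methylbut-1-yne | CC(C)C#C | starting material
19 | (E)-4,4,5,5-tetramethyl-2-(3-methylbut-1-en-1-yl)-1,3,2-dioxaborolane | CC(C)/C=C/B1OC(C)(C)C(C)(C)O1 | intermediate
20 | (10R)-5,4'-dihydroxy-6-iodo-7-methoxyoxepinoflavone (6-iodo diphenol, not isolated) | COc1cc2oc3c(c(=O)c2c(O)c1I)C[C@H](C(C)(C)O)Oc1cc(O)ccc1-3 | intermediate
21 | (10R)-5,4'-dihydroxy-7-methoxy-6-[(E)-3-methylbut-1-en-1-yl]oxepinoflavone (CNP0216454.1) | COc1cc2oc3c(c(=O)c2c(O)c1/C=C/C(C)C)C[C@H](C(C)(C)O)Oc1cc(O)ccc1-3 | target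

Total step count: 15. Longest linear sequence: 13 steps (steps 1–5, 7–13 and 15); steps 6 and 14 are side branches.

Steps most likely to fail

Step 8. Insertion of the hindered 2-bromoaryl alkyne into the acyl–rhodium bond may be slow at the temperature needed, so that decarbonylation or protodemetalation of the acyl rhodacycle wins. The insertion may also take the reverse orientation, or hot acetic acid may strip the acetonide. The fallback separates C–C from C–O bond formation and sets out from 10 and 11. Chelation-assisted hydroacylation with monovalent rhodium ([RhCl(cod)]2, dppf, Na2CO3, toluene, 110 °C; no oxidant and no acid) should add the acyl group to the CH2-bearing alkyne carbon and hydrogen to the aryl-bearing one, giving the (E)-α-substituted 2'-hydroxychalcone F1. Oxidative cyclisation with catalytic I2 in DMSO at 110 °C (oxa-Michael addition, α-iodination, loss of HI) then returns to the route at 12, or at 13 if the acetonide is lost on the way.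

Step 10. β-Hydride elimination from the palladium C10 alkoxide (ketone formation with hydrodebromination) may compete with C–O reductive elimination. The tertiary hydroxyl may also be arylated, or the alkoxide may add to C2 and open the pyranone under base. The fallback makes ring B the nucleophile and C10 the electrophile, with two inversions, and sets out from 13. Mesylation of the secondary hydroxyl (MsCl, Et3N, CH2Cl2, −20 °C) should give the secondary mesylate F2. K2CO3 in MeOH closes the (S)-configured trisubstituted epoxide F3 with inversion at C10. Miyaura borylation (B2pin2, PdCl2(dppf), KOAc, dioxane, 80 °C) gives the aryl boronate F4, and oxidation (NaBO3·4H2O, THF–H2O) gives the 2'-phenol F5. The phenoxide of F5 (K2CO3, DMF, 60 °C) opens the epoxide at C10 in a 7-exo-tet attack with a second inversion, so the R configuration is restored and the route is rejoined at 14.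

Step 11. Under BCl3 the tertiary carbinol may ionise (chloride or alkene formation, hydride shift), or the C10–O bond of the oxepine may be cleaved by boron chelation between the ether and hydroxyl oxygens. The fallback unmasks the two phenols separately without a boron halide and sets out from 14. Hydrogenolysis (H2, palladium on carbon, EtOAc–MeOH, rt) should remove only the benzyl group and give the 4'-phenol F6. Chelation-controlled demethylation of the 5-methyl ether with MgI2·OEt2 (THF–toluene, 60 °C) then returns to the route at 15.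

Further compounds
F1 | step 8 | (E)-3-[4-(benzyloxy)-2-bromophenyl]-1-(2-hydroxy-4,6-dimethoxyphenyl)-2-{[(4R)-2,2,5,5-tetramethyl-1,3-dioxolan-4-yl]methyl}prop-2-en-1-one | COc1cc(O)c(C(=O)/C(C[C@H]2OC(C)(C)OC2(C)C)=C/c2ccc(OCc3ccccc3)cc2Br)c(OC)c1
F2 | step 10 | (2R)-1-{2-[4-(benzyloxy)-2-bromophenyl]-5,7-dimethoxy-4-oxo-4H-chromen-3-yl}-3-hydroxy-3-methylbutan-2-yl methanesulfonate | COc1cc2oc(-c3ccc(OCc4ccccc4)cc3Br)c(C[C@@H](OS(C)(=O)=O)C(C)(C)O)c(=O)c2c(OC)c1
F3 | step 10 | 2-[4-(benzyloxy)-2-bromophenyl]-3-{[(2S)-3,3-dimethyloxiran-2-yl]methyl}-5,7-dimethoxy-4H-chromen-4-one | COc1cc2oc(-c3ccc(OCc4ccccc4)cc3Br)c(C[C@@H]3OC3(C)C)c(=O)c2c(OC)c1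
F4 | step 10 | 2-[4-(benzyloxy)-2-(4,4,5,5-tetramethyl-1,3,2-dioxaborolan-2-yl)phenyl]-3-{[(2S)-3,3-dimethyloxiran-2-yl]methyl}-5,7-dimethoxy-4H-chromen-4-one | COc1cc2oc(-c3ccc(OCc4ccccc4)cc3B3OC(C)(C)C(C)(C)O3)c(C[C@@H]3OC3(C)C)c(=O)c2c(OC)c1
F5 | step 10 | 2-[4-(benzyloxy)-2-hydroxyphenyl]-3-{[(2S)-3,3-dimethyloxiran-2-yl]methyl}-5,7-dimethoxy-4H-chromen-4-one | COc1cc2oc(-c3ccc(OCc4ccccc4)cc3O)c(C[C@@H]3OC3(C)C)c(=O)c2c(OC)c1
F6 | step 11 | (10R)-4'-hydroxy-5,7-dimethoxyoxepinoflavone | COc1cc2oc3c(c(=O)c2c(OC)c1)C[C@H](C(C)(C)O)Oc1cc(O)ccc1-3
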